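## Retrosynthetic overview

1. Target 15 ⇐ dibenzoate 14 by hydrogenolysis of two aryl benzyl ethers; 14 ⇐ (2R,3R)-diol 12 by double benzoylation.
2. 12 ⇐ (2R,3R)-dibenzylsuccinyl bis-imide 11 by reductive removal of both auxiliaries; the two imide carbonyls become the two CH2O carbons.
3. Key step: 11 ⇐ C2-symmetric succinyl bis-imide 4 + bromides 6 and 8. The bis-enolate of 4 is benzylated twice in one flask with two different bromides; the first C–C bond breaks the C2 symmetry, and each (R)-auxiliary sets the centre next to it.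
4. 4 ⇐ succinyl chloride + 2 × (R)-4-benzyl-2-oxazolidinone; 6 and 8 ⇐ the O-benzyl isovanillyl and vanillyl alcohols.
5. Rings: none is formed. The arene rings are bought in, and the two oxazolidinone rings are carried from step 1 to step 5 and then recovered.

Assumption: the metalated species of steps 1 and 4 are numbered as non-isolated intermediates (3, 9, 10); other transient species (tetrahedral adducts, borates, enolates inside the fallbacks) are treated as mechanistic and carry no entry; compounds 1, 2, 5, 7 and 13 are taken as catalogue materials.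

## Route

Step 1
Reactants: 1 (4R)-4-benzyl-1,3-oxazolidin-2-one; 2 succinyl chloride
Product: 4 3,3'-butanedioylbis[(4R)-4-benzyl-1,3-oxazolidin-2-one], via N-lithio oxazolidinone 3 (not isolated)
Conditions: 1 (2.05 equiv), n-BuLi (2.05 equiv), THF, −78 °C, 30 min; then 2 (1.0 equiv), −78 → 0 °C; aq NH4Cl
Reagents that add atoms: n-butyllithium, [Li]CCCC (supplies only the Li of 3; no atom of 4)
Why: N-acylation of the lithiated oxazolidinone at both acyl chloride termini (Evans imide formation); no stereocentre is made, and the two identical (R)-auxiliaries make 4 C2-symmetric.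

Step 2
Reactants: 5 [3-(benzyloxy)-4-methoxyphenyl]methanol
Product: 6 2-(benzyloxy)-4-(bromomethyl)-1-methoxybenzene
Conditions: PBr3 (0.4 equiv), CH2Cl2, 0 °C, 1 h; cold NaHCO3 wash, used at once
Reagents that add atoms: phosphorus tribromide, BrP(Br)Br
Why: PBr3 bromination of a primary benzylic alcohol through its phosphite ester (SN2-type displacement); the aryl benzyl and methyl ethers are inert at 0 °C.

Step 3
Reactants: 7 [4-(benzyloxy)-3-methoxyphenyl]methanol
Product: 8 1-(benzyloxy)-4-(bromomethyl)-2-methoxybenzene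
Conditions: PBr3 (0.4 equiv), CH2Cl2, 0 °C, 1 h; cold NaHCO3 wash, used at once
Reagents that add atoms: phosphorus tribromide, BrP(Br)Br
Why: Same PBr3 bromination of a primary benzylic alcohol as in step 2; no stereocentre is involved.

Step 4
Reactants: 4 3,3'-butanedioylbis[(4R)-4-benzyl-1,3-oxazolidin-2-one]; 6 2-(benzyloxy)-4-(bromomethyl)-1-methoxybenzene; 8 1-(benzyloxy)-4-(bromomethyl)-2-methoxybenzene
Product: 11 3,3'-{(2R,3R)-2-[3-(benzyloxy)-4-methoxybenzyl]-3-[4-(benzyloxy)-3-methoxybenzyl]butanedioyl}bis[(4R)-4-benzyl-1,3-oxazolidin-2-one], via dilithium bis-enolate 9 (not isolated), via mono-benzylated lithium enolate 10 (not isolated)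
Conditions: LDA (2.05 equiv), THF, −78 °C (briefly −40 °C, back to −78 °C); 6 (1.00 equiv), −78 °C, 2 h; then 8 (1.5 equiv), DMPU, −78 → −20 °C; AcOH quench
Reagents that add atoms: lithium diisopropylamide, [Li]N(C(C)C)C(C)C (supplies only the Li of 9 and 10; no atom of 11)
Why: Proposed new method: double deprotonation of 4 should give the chelated bis-(Z)-enolate 9, a buta-1,3-diene-1,4-diolate that is the imide counterpart of the known α,α'-dianions of succinic esters and amides, in which the C2 axis places both auxiliary benzyl groups on the same π-face; because this dianion is far more nucleophilic than any mono-enolate, one equivalent of 6 is consumed in a symmetry-breaking C-benzylation on the open face to give 10 with C2 set as R and with no proton transfer that could lead to homo-dialkylation, and 10 is then benzylated by 8 opposite the benzyl group of the second auxiliary to set C3 as R; the closest known reaction type is the Evans asymmetric alkylation of N-acyloxazolidinone enolates.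

Step 5
Reactants: 11 3,3'-{(2R,3R)-2-[3-(benzyloxy)-4-methoxybenzyl]-3-[4-(benzyloxy)-3-methoxybenzyl]butanedioyl}bis[(4R)-4-benzyl-1,3-oxazolidin-2-one]
Product: 12 (2R,3R)-2-[3-(benzyloxy)-4-methoxybenzyl]-3-[4-(benzyloxy)-3-methoxybenzyl]butane-1,4-diol
Conditions: LiBH4 (5 equiv), H2O (2 equiv), Et2O–THF, 0 °C → rt; aq NaOH work-up, 1 recovered
Reagents that add atoms: none
Why: Reductive cleavage of N-acyloxazolidinones by hydride attack at the exocyclic carbonyls turns both imides into CH2OH without touching the α-stereocentres, and benzyl ethers are inert to LiBH4.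

Step 6
Reactants: 12 (2R,3R)-2-[3-(benzyloxy)-4-methoxybenzyl]-3-[4-(benzyloxy)-3-methoxybenzyl]butane-1,4-diol; 13 benzoyl chloride
Product: 14 (2R,3R)-2-[3-(benzyloxy)-4-methoxybenzyl]-3-[4-(benzyloxy)-3-methoxybenzyl]butane-1,4-diyl dibenzoate
Conditions: 13 (2.5 equiv), Et3N (4 equiv), DMAP (0.1 equiv), CH2Cl2, 0 °C → rt
Reagents that add atoms: none
Why: DMAP-catalysed O-acylation of two primary alcohols (nucleophilic-catalysis esterification); the phenols are masked as benzyl ethers, so only the diol is benzoylated and no stereocentre is touched.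

Step 7
Reactants: 14 (2R,3R)-2-[3-(benzyloxy)-4-methoxybenzyl]-3-[4-(benzyloxy)-3-methoxybenzyl]butane-1,4-diyl dibenzoate
Product: 15 (2R,3R)-2-(3-hydroxy-4-methoxybenzyl)-3-(4-hydroxy-3-methoxybenzyl)butane-1,4-diyl dibenzoate
Conditions: H2 (1 atm), 10% Pd/C, EtOAc–EtOH, rt
Reagents that add atoms: none
Why: Pd-catalysed hydrogenolysis cleaves only the two aryl benzyl ethers; the alkyl benzoates, the methyl ethers and the non-benzylic C–O bonds are inert, and both stereocentres are remote from any reacting bond.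

## Compound list

1 | (4R)-4-benzyl-1,3-oxazolidin-2-one | O=C1N[C@H](Cc2ccccc2)CO1 | starting material
2 | succinyl chloride (butanedioyl dichloride) | O=C(Cl)CCC(=O)Cl | starting material
3 | (4R)-4-benzyl-3-lithio-1,3-oxazolidin-2-one | O=C1N([Li])[C@H](Cc2ccccc2)CO1 | intermediate (not isolated)
4 | 3,3'-butanedioylbis[(4R)-4-benzyl-1,3-oxazolidin-2-one] | O=C(CCC(=O)N1[C@H](Cc2ccccc2)COC1=O)N1[C@H](Cc2ccccc2)COC1=O | intermediate
5 | [3-(benzyloxy)-4-methoxyphenyl]methanol | COc1ccc(CO)cc1OCc1ccccc1 | starting material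
6 | 2-(benzyloxy)-4-(bromomethyl)-1-methoxybenzene | COc1ccc(CBr)cc1OCc1ccccc1 | intermediate
7 | [4-(benzyloxy)-3-methoxyphenyl]methanol | COc1cc(CO)ccc1OCc1ccccc1 | starting material
8 | 1-(benzyloxy)-4-(bromomethyl)-2-methoxybenzene | COc1cc(CBr)ccc1OCc1ccccc1 | intermediate
9 | dilithium (1Z,3Z)-1,4-bis[(4R)-4-benzyl-2-oxo-1,3-oxazolidin-3-yl]buta-1,3-diene-1,4-diolate | [Li]O/C(N1[C@H](Cc2ccccc2)COC1=O)=C\C=C(/O[Li])N1[C@H](Cc2ccccc2)COC1=O | intermediate (not isolated)
10 | lithium (1Z,3R)-3-[3-(benzyloxy)-4-methoxybenzyl]-1,4-bis[(4R)-4-benzyl-2-oxo-1,3-oxazolidin-3-yl]-4-oxobut-1-en-1-olate | COc1ccc(C[C@@H](C(=O)N2[C@H](Cc3ccccc3)COC2=O)/C=C(\O[Li])N2[C@H](Cc3ccccc3)COC2=O)cc1OCc1ccccc1 | intermediate (not isolated)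
11 | 3,3'-{(2R,3R)-2-[3-(benzyloxy)-4-methoxybenzyl]-3-[4-(benzyloxy)-3-methoxybenzyl]butanedioyl}bis[(4R)-4-benzyl-1,3-oxazolidin-2-one] | COc1ccc(C[C@@H](C(=O)N2[C@H](Cc3ccccc3)COC2=O)[C@H](C(=O)N2[C@H](Cc3ccccc3)COC2=O)Cc2ccc(OCc3ccccc3)c(OC)c2)cc1OCc1ccccc1 | intermediate
12 | (2R,3R)-2-[3-(benzyloxy)-4-methoxybenzyl]-3-[4-(benzyloxy)-3-methoxybenzyl]butane-1,4-diol | COc1ccc(C[C@@H](CO)[C@H](CO)Cc2ccc(OCc3ccccc3)c(OC)c2)cc1OCc1ccccc1 | intermediate
13 | benzoyl chloride | O=C(Cl)c1ccccc1 | starting material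
14 | (2R,3R)-2-[3-(benzyloxy)-4-methoxybenzyl]-3-[4-(benzyloxy)-3-methoxybenzyl]butane-1,4-diyl dibenzoate | COc1ccc(C[C@@H](COC(=O)c2ccccc2)[C@H](COC(=O)c2ccccc2)Cc2ccc(OCc3ccccc3)c(OC)c2)cc1OCc1ccccc1 | intermediate
15 | (2R,3R)-2-(3-hydroxy-4-methoxybenzyl)-3-(4-hydroxy-3-methoxybenzyl)butane-1,4-diyl dibenzoate (CNP0306197.1) | COc1ccc(C[C@@H](COC(=O)c2ccccc2)[C@H](COC(=O)c2ccccc2)Cc2ccc(O)c(OC)c2)cc1O | target

## Step count

Total steps: 7. Longest linear sequence: 5 (steps 1, 4, 5, 6, 7; equally 2, 4, 5, 6, 7).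

## Three steps most likely to fail

**Step 4 (highest risk).** The second deprotonation may be incomplete, and the electron-rich dianion 9 may be oxidised by the bromide or lose an oxazolidinone anion. Enolate 10 may cyclise by O-acylation onto the distal imide on warming. Any homo-dibenzylated product is isomeric with 11 and hard to remove.

The fallback sets out from 1 (as its lithium salt 3), uses 6 and 8, and comes back to the route at 12. It gives up the symmetric precursor and sets the second centre by substrate control on a ring.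
- 3 is acylated with methyl 4-chloro-4-oxobutanoate to methyl 4-[(4R)-4-benzyl-2-oxo-1,3-oxazolidin-3-yl]-4-oxobutanoate F1.
- Ordinary Evans benzylation of this mono-imide with 6 (NaHMDS, THF, −78 °C) gives methyl (3R)-3-[3-(benzyloxy)-4-methoxybenzyl]-4-[(4R)-4-benzyl-2-oxo-1,3-oxazolidin-3-yl]-4-oxobutanoate F2.
- NaBH4 in THF–H2O removes the auxiliary and spares the ester, giving methyl (3R)-3-[3-(benzyloxy)-4-methoxybenzyl]-4-hydroxybutanoate F3.
- F3 closes with catalytic TsOH to (4R)-4-[3-(benzyloxy)-4-methoxybenzyl]oxolan-2-one F4.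
- Alkylation of the lactone with 8 (LiHMDS, THF, −78 °C) occurs anti to the C4 substituent and gives the trans lactone (3R,4R)-4-[3-(benzyloxy)-4-methoxybenzyl]-3-[4-(benzyloxy)-3-methoxybenzyl]oxolan-2-one F5.
- LiAlH4 in THF opens F5 to diol 12.

**Step 5.** Both imides are α-branched and hindered, so hydride may open the oxazolidinone ring (endocyclic cleavage) or stop after one reduction. The fallback sets out from 11 and comes back at 12. It separates auxiliary removal from reduction: LiOH/H2O2 in THF–H2O at 0 °C hydrolyses both imides to (2R,3R)-2-[3-(benzyloxy)-4-methoxybenzyl]-3-[4-(benzyloxy)-3-methoxybenzyl]butanedioic acid F6, and BH3·SMe2 in THF reduces the diacid to 12.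

**Step 1.** Succinyl chloride can give ketene-derived or cyclised by-products under basic conditions, or stop at mono-acylation. The fallback sets out from 1 (as 3) and comes back at 4. It builds the diacyl unit in a non-enolisable form: 3 is acylated with fumaryl chloride to (2E)-1,4-bis[(4R)-4-benzyl-2-oxo-1,3-oxazolidin-3-yl]but-2-ene-1,4-dione F7, and hydrogenation of the electron-poor alkene (H2, Pd/C, EtOAc) gives 4.

## Further compounds

F1 | step 4 | methyl 4-[(4R)-4-benzyl-2-oxo-1,3-oxazolidin-3-yl]-4-oxobutanoate | COC(=O)CCC(=O)N1[C@H](Cc2ccccc2)COC1=O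
F2 | step 4 | methyl (3R)-3-[3-(benzyloxy)-4-methoxybenzyl]-4-[(4R)-4-benzyl-2-oxo-1,3-oxazolidin-3-yl]-4-oxobutanoate | COc1ccc(C[C@@H](C(=O)N2[C@H](Cc3ccccc3)COC2=O)CC(=O)OC)cc1OCc1ccccc1
F3 | step 4 | methyl (3R)-3-[3-(benzyloxy)-4-methoxybenzyl]-4-hydroxybutanoate | COc1ccc(C[C@@H](CO)CC(=O)OC)cc1OCc1ccccc1
F4 | step 4 | (4R)-4-[3-(benzyloxy)-4-methoxybenzyl]oxolan-2-one | COc1ccc(C[C@@H](CO2)CC2=O)cc1OCc1ccccc1
F5 | step 4 | (3R,4R)-4-[3-(benzyloxy)-4-methoxybenzyl]-3-[4-(benzyloxy)-3-methoxybenzyl]oxolan-2-one | COc1ccc(C[C@@H](CO2)[C@H](C2=O)Cc2ccc(OCc3ccccc3)c(OC)c2)cc1OCc1ccccc1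
F6 | step 5 | (2R,3R)-2-[3-(benzyloxy)-4-methoxybenzyl]-3-[4-(benzyloxy)-3-methoxybenzyl]butanedioic acid | COc1ccc(C[C@@H](C(=O)O)[C@H](C(=O)O)Cc2ccc(OCc3ccccc3)c(OC)c2)cc1OCc1ccccc1
F7 | step 1 | (2E)-1,4-bis[(4R)-4-benzyl-2-oxo-1,3-oxazolidin-3-yl]but-2-ene-1,4-dione | O=C(/C=C/C(=O)N1[C@H](Cc2ccccc2)COC1=O)N1[C@H](Cc2ccccc2)COC1=O
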